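The route rests on cutting the C9–C10 bond and the O–C7 bond of the spiro δ-lactone (ring B: C10, C20, O, C7, C8, C9). C10 and C9 are each β to a carbonyl (C6 and C7), a like-polarity pair that ionic chemistry cannot join directly, so a nucleophilic tertiary C10 radical is used. In one operation, photoredox decarboxylation of a ring A hydroxy acid (C10 carrying CO2H and C20H2OH, C5 carrying a silyloxymethyl arm, C3=C4 olefin) adds the C10 radical to methyl acrylate trans to the C5 arm and the hydroxy ester closes ring B. Rings C and D are then annulated on the lactone.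

Key step: step 6

Remark: atom labels C1–C20 follow the ent-kaurane numbering of the target (C10 spiro carbon, C20 lactone OCH2, C7 lactone carbonyl, C6 aldehyde carbon, C15 ketone, C17 exocyclic methylene). "C5 arm" means the C6 substituent on C5. t-Bu-box = 2,2'-(propane-2,2-diyl)bis[(4S)-4-tert-butyl-4,5-dihydro-1,3-oxazole]. Compounds 1, 4, 9 and 16 are assumed to be purchased.

Step 1
Reactants: 1 (2E)-3-methylpent-2-en-4-yn-1-ol
Product: 2 tert-butyl{[(2E)-3-methylpent-2-en-4-yn-1-yl]oxy}diphenylsilane
Conditions: TBDPSCl, imidazole, DMF, 0 °C → rt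
Reagents that add atoms: tert-butyl(chloro)diphenylsilane, CC(C)(C)[Si](Cl)(c1ccccc1)c1ccccc1
Why: Standard silylation of a primary alcohol; the bulky, acid-stable silyl ether is chosen because it must later shield one face of ring A and survive the acidic lactonisation and acetolysis steps.

Step 2
Reactants: 2 tert-butyl{[(2E)-3-methylpent-2-en-4-yn-1-yl]oxy}diphenylsilane
Product: 3 tert-butyl{[(2E)-3-methylpenta-2,4-dien-1-yl]oxy}diphenylsilane
Conditions: H2 (1 atm), Pd/CaCO3 poisoned with Pb(OAc)2, quinoline, hexane/EtOAc, rt, stopped after 1 equiv H2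
Reagents that add atoms: none
Why: Lindlar semihydrogenation reduces the terminal alkyne to the vinyl group and leaves the trisubstituted E-olefin alone, so the E-diene geometry needed for the cycloaddition is already in place.

Step 3
Reactants: 3 tert-butyl{[(2E)-3-methylpenta-2,4-dien-1-yl]oxy}diphenylsilane; 4 3-acryloyl-1,3-oxazolidin-2-one
Product: 5 3-{[(1S,2S)-2-({[tert-butyl(diphenyl)silyl]oxy}methyl)-3-methylcyclohex-3-en-1-yl]carbonyl}-1,3-oxazolidin-2-one (cis adduct)
Conditions: [Cu((S,S)-t-Bu-box)](SbF6)2 (10 mol %), CH2Cl2, −20 °C → rt; minor trans adduct removed by chromatography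
Reagents that add atoms: none
Why: Catalytic enantioselective Diels–Alder reaction of a chelating acrylimide under a C2-symmetric bis(oxazoline)copper Lewis acid, in which the tert-butyl group blocks one face of the s-cis imide and the substituted terminus of the E-diene bonds to the α-carbon ("ortho") in an endo transition state, setting C5 (and, temporarily, C10); the trans adduct is removed because it would carry the opposite C5 configuration once C10 is erased.

Step 4
Reactants: 5 cis Diels–Alder imide
Product: 7 (1S,2S)-2-({[tert-butyl(diphenyl)silyl]oxy}methyl)-3-methylcyclohex-3-ene-1-carboxylic acid, via peroxy acid 6 (not isolated)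
Conditions: LiOH, H2O2, THF/H2O, 0 °C; then Na2SO3; then 1 M HCl
Reagents that add atoms: hydrogen peroxide, OO
Why: Hydroperoxide cleaves the exocyclic imide carbonyl selectively (standard N-acyl oxazolidinone hydrolysis) and sulfite reduces the percarboxylate to the acid; C5 is not epimerisable and the configuration at C10 does not matter because it is erased in step 6.

Step 5
Reactants: 7 (1S,2S)-cyclohexene carboxylic acid
Product: 8 (1S,2R)-2-({[tert-butyl(diphenyl)silyl]oxy}methyl)-1-(hydroxymethyl)-3-methylcyclohex-3-ene-1-carboxylic acid (ring A hydroxy acid)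
Conditions: LDA (2.2 equiv), THF, −78 → 0 °C; CH2O (gas, from cracked paraformaldehyde), −78 °C → rt; then 1 M HCl
Reagents that add atoms: formaldehyde, C=O
Why: Aldol hydroxymethylation of a carboxylic acid dianion builds the quaternary C10 bearing CO2H and C20H2OH; formaldehyde should enter anti to the C5 arm (the epimer drawn), but either C10 epimer serves because C10 becomes a planar radical in step 6.

Step 6
Reactants: 8 ring A hydroxy acid; 9 methyl acrylate
Product: 11 (6R,7R)-7-({[tert-butyl(diphenyl)silyl]oxy}methyl)-8-methyl-2-oxaspiro[5.5]undec-8-en-3-one (ring A spiro δ-lactone), via hydroxy ester 10 (not isolated)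
Conditions: Ir[dF(CF3)ppy]2(dtbbpy)PF6 (1 mol %), K2HPO4, DMF, blue LEDs, rt; then CSA (10 mol %), CH2Cl2, rt
Reagents that add atoms: none
Why: The photoexcited iridium complex oxidises the carboxylate of 8, CO2 is lost, and the planar, nucleophilic tertiary C10 radical adds to the unsubstituted terminus of methyl acrylate (C9); the α-ester radical is then reduced to the enolate by the reduced photocatalyst and protonated to give hydroxy ester 10. This is the known photoredox decarboxylative Giese addition of tertiary carboxylic acids to acrylates, applied to a β-hydroxy acid. Ring B closes on acid treatment by 6-exo-trig acyl substitution of the C20 hydroxyl at the ester carbonyl C7, with loss of methanol. The one new stereocentre, C10, is controlled by the neighbouring C5 stereocentre: the pseudoaxial silyloxymethyl arm covers one face of the radical, so the acrylate bonds on the other face and C9 ends up trans to C6 with C20 cis to it. The step needs this facial selectivity and capture of the adduct radical before it can attack the C3=C4 olefin; the bulky silyl ether and the fast reduction of the electrophilic α-ester radical are expected to secure both, and since C10 is planar in the radical both C10 epimers of 8 give the same lactone.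

Step 7
Reactants: 11 ring A spiro δ-lactone
Product: 12 (6R,7R)-4-acetyl-7-({[tert-butyl(diphenyl)silyl]oxy}methyl)-8-methyl-2-oxaspiro[5.5]undec-8-en-3-one (C8-acetyl lactone; C8 epimers and enol)
Conditions: LDA, THF, −78 °C; MeC(O)N(OMe)Me, −78 → 0 °C; aq. NH4Cl
Reagents that add atoms: N-methoxy-N-methylacetamide, CC(=O)N(C)OC
Why: Crossed Claisen acylation of the lactone lithium enolate (C8 is the only enolisable carbon) with a Weinreb amide, whose stable tetrahedral adduct prevents over-addition and releases the β-keto lactone on work-up.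

Step 8
Reactants: 12 C8-acetyl lactone
Product: 15 (6R,7R)-4-acetyl-7-({[tert-butyl(diphenyl)silyl]oxy}methyl)-8-methyl-2-oxaspiro[5.5]undeca-4,8-dien-3-one (C8=C9 keto lactone), via selenide 13 (not isolated), via selenoxide 14 (not isolated)
Conditions: PhSeCl, pyridine, CH2Cl2, 0 °C; then H2O2 (30%), 0 °C → rt
Reagents that add atoms: none
Why: Selenenylation of the β-dicarbonyl enol followed by oxidation and syn selenoxide elimination, whose only β-hydrogens are on C9, gives the doubly activated C8=C9 dienophile, which is used at once.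

Step 9
Reactants: 15 C8=C9 keto lactone; 16 buta-1,3-diene
Product: 17 ring C cycloadduct (8-acetyl lactone with cis-fused cyclohexene ring C, C12=C13; C11 and C14 on the C1 face of ring B, acetyl and H9 on the C5 face)
Conditions: ZnCl2, buta-1,3-diene (excess), CH2Cl2, −20 °C → rt, sealed tube
Reagents that add atoms: none
Why: Lewis acid-promoted Diels–Alder reaction of a chelated 2-acyl enoate builds ring C suprafacially (C8–C14 and C9–C11 cis), and the diene should approach the face of C8=C9 flanked by the C1 methylene, away from C5 and its silyloxymethyl arm, which sets C8 and C9.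

Step 10
Reactants: 17 ring C cycloadduct
Product: 18 tert-butyldimethylsilyl enol ether of 17 (C15(OSi)=C16H2)
Conditions: TBSOTf, Et3N, CH2Cl2, 0 °C
Reagents that add atoms: tert-butyldimethylsilyl trifluoromethanesulfonate, CC(C)(C)[Si](C)(C)OS(=O)(=O)C(F)(F)F
Why: Soft enolisation and O-silylation of the methyl ketone gives the terminal silyl enol ether, because the CH3 group (C16) is the only enolisable position once C8 is quaternary.

Step 11
Reactants: 18 silyl enol ether
Product: 19 tetracyclic keto lactone with ring D closed (C16–C13 bond, bicyclo[3.2.1]octene with C11=C12, C15 ketone)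
Conditions: Pd(OAc)2 (1.1 equiv), DMSO, 45 °C
Reagents that add atoms: none
Why: Palladium-mediated oxidative cyclisation of a silyl enol ether onto an olefin (cycloalkenylation: palladium enolate, 5-exo insertion of C12=C13, syn β-hydride elimination toward C11) forms C16–C13, with C13 fixed by the bridging geometry from C8 and no competing dehydrogenation because C8 carries no hydrogen.

Step 12
Reactants: 19 unsaturated tetracyclic keto lactone
Product: 20 saturated tetracyclic keto lactone (bicyclo[3.2.1]octan-15-one, C16H2)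
Conditions: H2 (1 atm), RhCl(PPh3)3 (10 mol %), benzene, rt
Reagents that add atoms: none
Why: Homogeneous hydrogenation with this rhodium catalyst reduces the strained cis-disubstituted C11=C12 olefin much faster than the hindered trisubstituted C3=C4 olefin and creates no stereocentre.

Step 13
Reactants: 20 saturated tetracyclic keto lactone
Product: 22 15-oxo-16-methylene keto lactone (C6 silyl ether, C3=C4 olefin), via Mannich base 21 (not isolated)
Conditions: (CH2O)n, PhNHMe·CF3CO2H, THF, reflux
Reagents that add atoms: formaldehyde (as paraformaldehyde), C=O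
Why: One-pot α-methylenation (Mannich condensation, then loss of N-methylaniline) takes place at C16, the only enolisable carbon, and gives the exocyclic enone of ring D.

Step 14
Reactants: 22 15-oxo-16-methylene keto lactone
Product: 23 3,4-epoxide of 22 (oxygen on the ring A face opposite to C20 and the C5 arm)
Conditions: mCPBA, NaHCO3, CH2Cl2, 0 °C
Reagents that add atoms: 3-chloroperoxybenzoic acid, OOC(=O)c1cccc(Cl)c1
Why: Prilezhaev epoxidation selects the electron-rich trisubstituted C3=C4 olefin over the electron-poor enone, and the peracid should approach the face of ring A opposite to axial C20 and the C5 silyloxymethyl arm, which sets C3 and places the oxygen correctly for the opening.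

Step 15
Reactants: 23 3,4-epoxide
Product: 24 C4 acetate with free C3 hydroxyl (acetate cis to the C5 arm and C20, hydroxyl trans to the acetate; C6 silyl ether)
Conditions: AcOH, 40 °C
Reagents that add atoms: acetic acid, CC(=O)O
Why: Acid-promoted acetolysis of the trisubstituted epoxide occurs at the tertiary carbon C4 with inversion, which is also the trans-diaxial (Fürst–Plattner) mode of opening, so C4 is set with the acetate cis to the C5 arm and the C3 hydroxyl is left free.

Step 16
Reactants: 24 C4 acetate silyl ether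
Product: 25 C6 alcohol (C3,C6-diol with C4 acetate)
Conditions: HF·pyridine, pyridine, THF, 0 °C → rt
Reagents that add atoms: none
Why: Fluoride cleavage of the silyl ether under weakly acidic conditions frees the primary C6 hydroxyl without base-induced acetyl migration or attack on the enone.

Step 17
Reactants: 25 C6 alcohol
Product: 26 target CNP0199571.1
Conditions: TEMPO (10 mol %), PhI(OAc)2, CH2Cl2, rt
Reagents that add atoms: none
Why: Oxoammonium-mediated oxidation is selective for the primary C6 alcohol over the hindered secondary C3 alcohol and runs under non-basic conditions, so the β-acetoxy aldehyde should neither epimerise at C5 nor lose acetate.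

Compound list

1 | (2E)-3-methylpent-2-en-4-yn-1-ol | C#C/C(C)=C/CO | starting material
2 | tert-butyl{[(2E)-3-methylpent-2-en-4-yn-1-yl]oxy}diphenylsilane | C#C/C(C)=C/CO[Si](c1ccccc1)(c1ccccc1)C(C)(C)C | intermediate
3 | tert-butyl{[(2E)-3-methylpenta-2,4-dien-1-yl]oxy}diphenylsilane | C=C/C(C)=C/CO[Si](c1ccccc1)(c1ccccc1)C(C)(C)C | intermediate
4 | 3-acryloyl-1,3-oxazolidin-2-one | C=CC(=O)N1CCOC1=O | starting material
5 | 3-{[(1S,2S)-2-({[tert-butyl(diphenyl)silyl]oxy}methyl)-3-methylcyclohex-3-en-1-yl]carbonyl}-1,3-oxazolidin-2-one (acyl group and C5 arm cis) | O=C(N1CCOC1=O)[C@H]2CCC=C(C)[C@H]2CO[Si](c3ccccc3)(c4ccccc4)C(C)(C)C | intermediate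
6 | (1S,2S)-2-({[tert-butyl(diphenyl)silyl]oxy}methyl)-3-methylcyclohex-3-ene-1-carboperoxoic acid | OOC(=O)[C@H]1CCC=C(C)[C@H]1CO[Si](c2ccccc2)(c3ccccc3)C(C)(C)C | intermediate
7 | (1S,2S)-2-({[tert-butyl(diphenyl)silyl]oxy}methyl)-3-methylcyclohex-3-ene-1-carboxylic acid | OC(=O)[C@H]1CCC=C(C)[C@H]1CO[Si](c2ccccc2)(c3ccccc3)C(C)(C)C | intermediate
8 | (1S,2R)-2-({[tert-butyl(diphenyl)silyl]oxy}methyl)-1-(hydroxymethyl)-3-methylcyclohex-3-ene-1-carboxylic acid (CO2H cis to the C5 arm; the C10 epimer converges) | OC[C@@]1(CCC=C(C)[C@H]1CO[Si](c2ccccc2)(c3ccccc3)C(C)(C)C)C(=O)O | intermediate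
9 | methyl acrylate (methyl prop-2-enoate) | C=CC(=O)OC | starting material
10 | methyl 3-[(1R,2R)-2-({[tert-butyl(diphenyl)silyl]oxy}methyl)-1-(hydroxymethyl)-3-methylcyclohex-3-en-1-yl]propanoate | COC(=O)CC[C@@]1(CCC=C(C)[C@H]1CO[Si](c2ccccc2)(c3ccccc3)C(C)(C)C)CO | intermediate
11 | (6R,7R)-7-({[tert-butyl(diphenyl)silyl]oxy}methyl)-8-methyl-2-oxaspiro[5.5]undec-8-en-3-one (C20 cis to C6, C9 trans to C6) | O=C1CC[C@@]2(CCC=C(C)[C@H]2CO[Si](c3ccccc3)(c4ccccc4)C(C)(C)C)CO1 | intermediate
12 | (6R,7R)-4-acetyl-7-({[tert-butyl(diphenyl)silyl]oxy}methyl)-8-methyl-2-oxaspiro[5.5]undec-8-en-3-one (C8 epimers and enol) | CC(=O)C1C[C@@]2(CCC=C(C)[C@H]2CO[Si](c3ccccc3)(c4ccccc4)C(C)(C)C)COC1=O | intermediate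
13 | (6R,7R)-4-acetyl-4-(phenylselanyl)-7-({[tert-butyl(diphenyl)silyl]oxy}methyl)-8-methyl-2-oxaspiro[5.5]undec-8-en-3-one | CC(=O)C1([Se]c5ccccc5)C[C@@]2(CCC=C(C)[C@H]2CO[Si](c3ccccc3)(c4ccccc4)C(C)(C)C)COC1=O | intermediate
14 | selenoxide of 13 (4-acetyl-4-(phenylseleninyl) lactone) | CC(=O)C1([Se](=O)c5ccccc5)C[C@@]2(CCC=C(C)[C@H]2CO[Si](c3ccccc3)(c4ccccc4)C(C)(C)C)COC1=O | intermediate
15 | (6R,7R)-4-acetyl-7-({[tert-butyl(diphenyl)silyl]oxy}methyl)-8-methyl-2-oxaspiro[5.5]undeca-4,8-dien-3-one | CC(=O)C1=C[C@@]2(CCC=C(C)[C@H]2CO[Si](c3ccccc3)(c4ccccc4)C(C)(C)C)COC1=O | intermediate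
16 | buta-1,3-diene | C=CC=C | starting material
17 | ring C cycloadduct: 8-acetyl 7,20-lactone with cis-fused cyclohexene ring C (C12=C13); C11 and C14 on the C1 face of ring B, acetyl and H9 on the C5 face; ring A as in 11 | CC(=O)[C@]12CC=CC[C@H]1[C@@]3(CCC=C(C)[C@H]3CO[Si](c4ccccc4)(c5ccccc5)C(C)(C)C)COC2=O | intermediate
18 | tert-butyldimethylsilyl enol ether of 17 (C15(OSi)=C16H2) | C=C(O[Si](C)(C)C(C)(C)C)[C@]12CC=CC[C@H]1[C@@]3(CCC=C(C)[C@H]3CO[Si](c4ccccc4)(c5ccccc5)C(C)(C)C)COC2=O | intermediate
19 | tetracyclic keto lactone: C15–C16 bridge from C8 to C13 (bicyclo[3.2.1]octene), C11=C12 olefin, C15 ketone | C1C(=O)[C@]23C[C@H]1C=C[C@H]2[C@@]4(CCC=C(C)[C@H]4CO[Si](c5ccccc5)(c6ccccc6)C(C)(C)C)COC3=O | intermediate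
20 | 11,12-dihydro derivative of 19 (saturated bicyclo[3.2.1]octan-15-one) | C1C(=O)[C@]23C[C@H]1CC[C@H]2[C@@]4(CCC=C(C)[C@H]4CO[Si](c5ccccc5)(c6ccccc6)C(C)(C)C)COC3=O | intermediate
21 | 16-[(N-methylanilino)methyl] derivative of 20 (C16 epimers) | CN(c7ccccc7)CC1C(=O)[C@]23C[C@H]1CC[C@H]2[C@@]4(CCC=C(C)[C@H]4CO[Si](c5ccccc5)(c6ccccc6)C(C)(C)C)COC3=O | intermediate
22 | 15-oxo-16-methylene keto lactone with C6 silyl ether and C3=C4 olefin | C=C1C(=O)[C@]23C[C@H]1CC[C@H]2[C@@]4(CCC=C(C)[C@H]4CO[Si](c5ccccc5)(c6ccccc6)C(C)(C)C)COC3=O | intermediate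
23 | 3,4-epoxide of 22, oxygen on the ring A face opposite to C20 and C6 | C=C1C(=O)[C@]23C[C@H]1CC[C@H]2[C@@]4(CC[C@@H]5O[C@]5(C)[C@H]4CO[Si](c6ccccc6)(c7ccccc7)C(C)(C)C)COC3=O | intermediate
24 | C4 acetate (cis to C6 and C20), C3 alcohol (trans to the acetate), C6 silyl ether | C=C1C(=O)[C@]23C[C@H]1CC[C@H]2[C@@]4(CC[C@H](O)[C@@](C)(OC(C)=O)[C@H]4CO[Si](c5ccccc5)(c6ccccc6)C(C)(C)C)COC3=O | intermediate
25 | C6 primary alcohol of 24 (C3,C6-diol, C4 acetate) | C=C1C(=O)[C@]23C[C@H]1CC[C@H]2[C@@]4(CC[C@H](O)[C@@](C)(OC(C)=O)[C@H]4CO)COC3=O | intermediate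
26 | CNP0199571.1: spirolactone-type 6,7-seco-ent-kauranoid with C4 acetate, C3 hydroxyl, C6 aldehyde and 15-oxo-16-methylene ring D | C=C1C(=O)[C@]23C[C@H]1CC[C@H]2[C@@]1(CC[C@H](O)[C@@](C)(OC(C)=O)[C@H]1C=O)COC3=O | target

Total step count: 17. Longest linear sequence: 17 steps (from 1; compounds 4, 9 and 16 enter as purchased reagents).

Steps most likely to fail

Step 6 (key step). The C10 radical may be captured with too little facial discrimination, or the α-ester adduct radical may cyclise onto the C3=C4 olefin before it is reduced. The fallback forms the C9–C10 bond by enolate chemistry instead; it sets out from acid 7 and returns at lactone 11. The dianion of 7 (LDA, THF) is alkylated with allyl bromide on the face away from the C5 arm to give the allyl acid F1. LiAlH4 reduces the carboxyl group to give the neopentyl alcohol F2, whose CH2OH is C20. 9-BBN followed by NaOH/H2O2 hydroborates only the terminal olefin and gives the 1,5-diol F3. TEMPO/PhI(OAc)2 oxidises the unhindered C7 alcohol first, and the lactol that forms is oxidised on to lactone 11.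

Step 9. Cycloaddition at C9, which sits next to the quaternary C10, may be slow enough for the sensitive dienophile to decompose, or the diene may discriminate poorly between the two faces of C8=C9. The fallback builds ring C stepwise; it sets out from lactone 11 and returns at cycloadduct 17. LDA and PhSeBr give the α-selanyl lactone F4, and H2O2 gives the unsaturated lactone F5. Allylmagnesium bromide with CuBr·SMe2 and TMSCl adds an allyl group to C9 on the C1 face to give the allyl lactone F6. LDA and allyl bromide alkylate C8 trans to that group and give the diallyl lactone F7. Ring-closing metathesis with the second-generation Grubbs catalyst RuCl2(H2IMes)(PCy3)(=CHPh) closes ring C as the bicyclic lactone F8. The ring-fusion enolate of F8 (LDA) is acetylated with N-methoxy-N-methylacetamide on the face of H9, which should give the cis-fused keto lactone 17. This changes the bond-forming event at C9 but still relies on the C1 face being the more open one.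

Step 11. The palladium enolate may be protonated back to ketone 17, may close onto C12 instead of C13, or the new olefin may migrate. The fallback closes ring D by a radical; it sets out from silyl enol ether 18 and returns at ketone 20. NBS (THF, 0 °C) gives the bromomethyl ketone F9. Bu3SnH/AIBN (benzene, 80 °C, slow addition) generates the C16 radical, which should close 5-exo onto C13 and be reduced at C12, giving 20 directly so that step 12 is skipped. Its own weakness is that α-keto radicals can prefer the 6-endo mode, which would give the bicyclo[2.2.2] isomer.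

Further compounds

F1 | step 6 | 1-allyl-2-({[tert-butyl(diphenyl)silyl]oxy}methyl)-3-methylcyclohex-3-ene-1-carboxylic acid, allyl trans to the C5 arm | OC(=O)[C@@]1(CC=C)CCC=C(C)[C@H]1CO[Si](c2ccccc2)(c3ccccc3)C(C)(C)C
F2 | step 6 | [1-allyl-2-({[tert-butyl(diphenyl)silyl]oxy}methyl)-3-methylcyclohex-3-en-1-yl]methanol, CH2OH cis to the C5 arm | OC[C@@]1(CC=C)CCC=C(C)[C@H]1CO[Si](c2ccccc2)(c3ccccc3)C(C)(C)C
F3 | step 6 | 3-[2-({[tert-butyl(diphenyl)silyl]oxy}methyl)-1-(hydroxymethyl)-3-methylcyclohex-3-en-1-yl]propan-1-ol, configuration as in 10 | OC[C@@]1(CCCO)CCC=C(C)[C@H]1CO[Si](c2ccccc2)(c3ccccc3)C(C)(C)C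
F4 | step 9 | 4-(phenylselanyl) derivative of lactone 11 (C8 epimers) | O=C1C([Se]c5ccccc5)C[C@@]2(CCC=C(C)[C@H]2CO[Si](c3ccccc3)(c4ccccc4)C(C)(C)C)CO1
F5 | step 9 | 7-({[tert-butyl(diphenyl)silyl]oxy}methyl)-8-methyl-2-oxaspiro[5.5]undeca-4,8-dien-3-one (C8=C9 lactone) | O=C1C=C[C@@]2(CCC=C(C)[C@H]2CO[Si](c3ccccc3)(c4ccccc4)C(C)(C)C)CO1
F6 | step 9 | 5-allyl derivative of lactone 11 (allyl on C9, on the C1 face of ring B) | O=C1C[C@@H](CC=C)[C@@]2(CCC=C(C)[C@H]2CO[Si](c3ccccc3)(c4ccccc4)C(C)(C)C)CO1
F7 | step 9 | trans-4,5-diallyl derivative of lactone 11 (allyl groups on C8 and C9) | O=C1[C@H](CC=C)[C@@H](CC=C)[C@@]2(CCC=C(C)[C@H]2CO[Si](c3ccccc3)(c4ccccc4)C(C)(C)C)CO1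
F8 | step 9 | trans-fused bicyclic lactone with ring C closed (C12=C13), hydrogen on C8 | O=C1[C@@H]3CC=CC[C@H]3[C@@]2(CCC=C(C)[C@H]2CO[Si](c4ccccc4)(c5ccccc5)C(C)(C)C)CO1
F9 | step 11 | bromomethyl ketone of 17 (C16 bromide) | BrCC(=O)[C@]12CC=CC[C@H]1[C@@]3(CCC=C(C)[C@H]3CO[Si](c4ccccc4)(c5ccccc5)C(C)(C)C)COC2=O
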